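**Retrosynthetic overview**

1. Target 24 comes from 23 by chlorination at C5. 23 comes from hydroxy-enynone 22 by closing the pyran ring last (O2–C3, 6-endo-dig).
2. The carbocycle of 22 (as its bis-silyl ether 21) comes from diynone 14 and β-keto aldehyde 19. One flask forms C4a–C8a (enantioselective conjugate addition to the C4a≡C5 ynone) and C7–C8 (aldol), and with them C7, C8 and C8a.
3. Enabling feature: C8a is the central carbon of a latent 1,3-dicarbonyl (the acetyl C=O and the C8 carbinol, a former aldehyde) and is bonded to C4a, the β-carbon of the C4a=C5–C6=O enone; the C8 carbinol is also β to the C6 ketone. Ring C4a–C5–C6–C7–C8–C8a is therefore a Michael adduct and an aldol at once, and because C7 and C8a carry no hydrogen the aldol cannot dehydrate.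
4. 19 comes from isoxazole 15, a temporary ring that masks the β-keto aldehyde. 14 comes from vinyl iodide 5 (from (S)-2-methylbutanol), butadiyne 6 and lactate Weinreb amide 12, whose C7 configuration is erased in the key step.
5. Ring order: carbocycle (step 10), then pyran (step 12).

Key step: step 10

Remark: locants C1–C8a and O2 follow the isochromene numbering of the target; the pseudo-enantiomer of the cinchona catalyst that delivers 8aS is the one used.

**Route**

Step 1
Reactants: 1 (S)-2-methylbutan-1-ol; 2 2-(triphenylphosphoranylidene)propanal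
Product: 4 (S,E)-2,4-dimethylhex-2-enal, via (S)-2-methylbutanal 3 (not isolated)
Conditions: TEMPO (10 mol%), PhI(OAc)2, CH2Cl2, rt; then 2, 40 °C
Reagents that add atoms: none
Why: The non-basic TEMPO/PhI(OAc)2 oxidation should leave the α-stereocentre of the aldehyde intact, and the stabilised ylide traps it in situ in an E-selective Wittig olefination.

Step 2
Reactants: 4 (S,E)-2,4-dimethylhex-2-enal
Product: 5 (1E,3E,5S)-1-iodo-3,5-dimethylhepta-1,3-diene
Conditions: CrCl2, CHI3, THF, 0 °C → rt, dark
Reagents that add atoms: iodoform, IC(I)I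
Why: The Takai olefination converts aldehydes, enals included, into (E)-vinyl iodides and so sets the geometry of the outer side-chain double bond.

Step 3
Reactants: 5 (1E,3E,5S)-1-iodo-3,5-dimethylhepta-1,3-diene; 6 1,4-bis(trimethylsilyl)buta-1,3-diyne
Product: 9 trimethyl[(5E,7E,9S)-7,9-dimethylundeca-5,7-dien-1,3-diyn-1-yl]silane, via lithium 4-(trimethylsilyl)buta-1,3-diyn-1-ide 7 (not isolated), via bromo[4-(trimethylsilyl)buta-1,3-diyn-1-yl]zinc 8 (not isolated)
Conditions: 6, MeLi·LiBr, THF, rt; ZnBr2, 0 °C; then 5, Pd(PPh3)4 (5 mol%), rt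
Reagents that add atoms: none
Why: MeLi·LiBr cleaves one C–Si bond of 6 selectively, and the derived alkynylzinc couples with the alkenyl iodide under Pd(PPh3)4 (Negishi coupling) with retention of the E geometry.

Step 4
Reactants: 10 ethyl (S)-lactate
Product: 11 ethyl (S)-2-[(tert-butyldimethylsilyl)oxy]propanoate
Conditions: TBSCl, imidazole, DMF, rt
Reagents that add atoms: tert-butyldimethylsilyl chloride, CC(C)(C)[Si](C)(C)Cl
Why: Standard silylation of the secondary hydroxyl; the silyl ether later keeps the α-ketol oxygen from cyclising onto the ynone.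

Step 5
Reactants: 11 ethyl (S)-2-[(tert-butyldimethylsilyl)oxy]propanoate
Product: 12 (S)-2-[(tert-butyldimethylsilyl)oxy]-N-methoxy-N-methylpropanamide
Conditions: MeNH(OMe)·HCl, iPrMgCl, THF, −20 → 0 °C
Reagents that add atoms: N,O-dimethylhydroxylamine hydrochloride, CNOC.Cl
Why: Direct ester-to-Weinreb-amide conversion by the chloromagnesium amide of N,O-dimethylhydroxylamine, a standard aminolysis.

Step 6
Reactants: 9 trimethyl[(5E,7E,9S)-7,9-dimethylundeca-5,7-dien-1,3-diyn-1-yl]silane; 12 (S)-2-[(tert-butyldimethylsilyl)oxy]-N-methoxy-N-methylpropanamide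
Product: 14 (2S,8E,10E,12S)-2-[(tert-butyldimethylsilyl)oxy]-10,12-dimethyltetradeca-8,10-dien-4,6-diyn-3-one, via lithium (5E,7E,9S)-7,9-dimethylundeca-5,7-dien-1,3-diyn-1-ide 13 (not isolated)
Conditions: MeLi·LiBr, THF, 0 °C → rt; then 12, −78 → 0 °C; aq. NH4Cl
Reagents that add atoms: none
Why: MeLi·LiBr removes the alkynyl silyl group to give the lithium acetylide, which adds once to the Weinreb amide (stable chelate) and gives the ynone on work-up.

Step 7
Reactants: 15 ethyl 5-methylisoxazole-4-carboxylate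
Product: 16 (5-methylisoxazol-4-yl)methanol
Conditions: DIBAL-H (iBu2AlH), CH2Cl2, −78 → 0 °C; aq. Rochelle salt
Reagents that add atoms: none
Why: Hydride reduction of the ester to the primary alcohol; the isoxazole ring should be inert to iBu2AlH at low temperature.

Step 8
Reactants: 16 (5-methylisoxazol-4-yl)methanol
Product: 17 4-{[(tert-butyldimethylsilyl)oxy]methyl}-5-methylisoxazole
Conditions: TBSCl, imidazole, CH2Cl2, rt
Reagents that add atoms: tert-butyldimethylsilyl chloride, CC(C)(C)[Si](C)(C)Cl
Why: Standard silylation; a silyloxy group is a poor leaving group, so the later 1,3-dicarbonyl anion should not lose the C1 oxygen by β-elimination.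

Step 9
Reactants: 17 4-{[(tert-butyldimethylsilyl)oxy]methyl}-5-methylisoxazole
Product: 19 (Z)-3-{[(tert-butyldimethylsilyl)oxy]methyl}-4-hydroxybut-3-en-2-one (chelated enol of 2-{[(tert-butyldimethylsilyl)oxy]methyl}-3-oxobutanal), via (Z)-4-amino-3-{[(tert-butyldimethylsilyl)oxy]methyl}but-3-en-2-one 18 (not isolated)
Conditions: H2 (1 atm), Raney Ni, EtOH, rt; then oxalic acid, THF–H2O, 0 °C
Reagents that add atoms: water, O
Why: Hydrogenolysis of the isoxazole N–O bond unmasks the vinylogous amide (isoxazole as a masked 1,3-dicarbonyl), and brief mild acid hydrolysis releases the β-keto aldehyde as its enol.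

Step 10
Reactants: 14 (2S,8E,10E,12S)-2-[(tert-butyldimethylsilyl)oxy]-10,12-dimethyltetradeca-8,10-dien-4,6-diyn-3-one; 19 (Z)-3-{[(tert-butyldimethylsilyl)oxy]methyl}-4-hydroxybut-3-en-2-one
Product: 21 (4S,5R,6R)-4-acetyl-6-[(tert-butyldimethylsilyl)oxy]-4-{[(tert-butyldimethylsilyl)oxy]methyl}-3-[(3E,5E,7S)-5,7-dimethylnona-3,5-dien-1-yn-1-yl]-5-hydroxy-6-methylcyclohex-2-en-1-one, via Michael adduct 20 (not isolated)
Conditions: (DHQ)2PHAL or (DHQD)2PHAL (hydroquinine or hydroquinidine 1,4-phthalazinediyl diether, 10 mol%, pseudo-enantiomer as required for 8aS), toluene, −20 °C; then LiCl, DBU, THF, 0 °C → rt (same flask)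
Reagents that add atoms: none
Why: Proposed new method: the quinuclidine of the catalyst deprotonates the acidic enol of 19, and the chiral ion pair adds through C8a to C4a of ynone 14; protonation of the allenolate gives enone 20 with the quaternary C8a (8aS by catalyst-controlled face selection; the adduct is non-enolisable and cannot racemise), the closest known type being the cinchona-alkaloid-catalysed enantioselective conjugate addition of 2-substituted 1,3-dicarbonyl compounds to alkynones followed by a Robinson-type aldol. LiCl/DBU then enolises the C6 ketone towards C7 (soft enolisation) and the enolate closes the carbocycle onto the C8 aldehyde in a 6-(enolendo)-exo-trig aldol, the only ring this step closes. C8 is controlled by the lithium chelate between the aldehyde and acetyl oxygens: attack perpendicular to that chelate from the C4a side leaves acetyl pseudo-axial and the new hydroxyl pseudo-equatorial, that is cis to acetyl. C7 is controlled by the same chair, which should put methyl equatorial and the smaller silyloxy group axial beside the acetyl group, so that O7, O8 and the acetyl oxygen sit on one face around the lithium ion. The step is stereoconvergent: the C7 configuration of 14 is erased in the enolate, the E isomer of 20 should return to the cyclisable Z isomer by reversible conjugate addition of chloride or DBU, and the aldol is reversible but cannot dehydrate. It needs 1,4- over 1,6-addition to the diynone (1,6-attack would pass through a strained C3=C4=C4a=C5=C6–O cumulenolate) and the aldehyde rather than the acetyl group as aldol acceptor (higher electrophilicity; closure of the acetyl methyl enolate onto C6 is reversible).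

Step 11
Reactants: 21 (4S,5R,6R)-4-acetyl-6-[(tert-butyldimethylsilyl)oxy]-4-{[(tert-butyldimethylsilyl)oxy]methyl}-3-[(3E,5E,7S)-5,7-dimethylnona-3,5-dien-1-yn-1-yl]-5-hydroxy-6-methylcyclohex-2-en-1-one
Product: 22 (4S,5R,6R)-4-acetyl-3-[(3E,5E,7S)-5,7-dimethylnona-3,5-dien-1-yn-1-yl]-5,6-dihydroxy-4-(hydroxymethyl)-6-methylcyclohex-2-en-1-one
Conditions: HF·pyridine, pyridine, THF, 0 °C → rt
Reagents that add atoms: none
Why: Fluoride cleaves both silyl ethers (wherever a silyl shift between the cis O7 and O8 oxygens may have placed them) under non-basic conditions, so the C7–C8 aldol should not revert.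

Step 12
Reactants: 22 (4S,5R,6R)-4-acetyl-3-[(3E,5E,7S)-5,7-dimethylnona-3,5-dien-1-yn-1-yl]-5,6-dihydroxy-4-(hydroxymethyl)-6-methylcyclohex-2-en-1-one
Product: 23 (7R,8R,8aS)-8a-acetyl-3-[(1E,3E,5S)-3,5-dimethylhepta-1,3-dien-1-yl]-7,8-dihydroxy-7-methyl-1,7,8,8a-tetrahydro-6H-isochromen-6-one
Conditions: Ph3PAuCl (5 mol%), AgOTf (5 mol%), CH2Cl2, 0 °C → rt
Reagents that add atoms: none
Why: The cationic gold catalyst activates the C3≡C4 alkyne and the primary C1 hydroxyl adds at C3, the electrophilic end of the enynone, in a 6-endo-dig hydroalkoxylation (the cycloisomerisation used to close azaphilone pyran rings); attack by the C8 hydroxyl would create a bridgehead alkene.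

Step 13
Reactants: 23 (7R,8R,8aS)-8a-acetyl-3-[(1E,3E,5S)-3,5-dimethylhepta-1,3-dien-1-yl]-7,8-dihydroxy-7-methyl-1,7,8,8a-tetrahydro-6H-isochromen-6-one
Product: 24 (7R,8R,8aS)-8a-acetyl-5-chloro-3-[(1E,3E,5S)-3,5-dimethylhepta-1,3-dien-1-yl]-7,8-dihydroxy-7-methyl-1,7,8,8a-tetrahydro-6H-isochromen-6-one
Conditions: NCS, CH2Cl2, −20 → 0 °C
Reagents that add atoms: N-chlorosuccinimide, O=C1CCC(=O)N1Cl
Why: Electrophilic chlorination by addition–elimination at C5, the terminus of the cyclic dienol ether O2–C3=C4–C4a=C5 and the α-carbon of the C6 ketone (halogenation of vinylogous esters with N-halosuccinimides).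

**Compound list**

1 | (S)-2-methylbutan-1-ol | CC[C@H](C)CO | starting material
2 | 2-(triphenylphosphoranylidene)propanal | CC(C=O)=P(c1ccccc1)(c1ccccc1)c1ccccc1 | starting material
3 | (S)-2-methylbutanal | CC[C@H](C)C=O | intermediate
4 | (S,E)-2,4-dimethylhex-2-enal | CC[C@H](C)/C=C(C)/C=O | intermediate
5 | (1E,3E,5S)-1-iodo-3,5-dimethylhepta-1,3-diene | CC[C@H](C)/C=C(C)/C=C/I | intermediate
6 | 1,4-bis(trimethylsilyl)buta-1,3-diyne | C[Si](C)(C)C#CC#C[Si](C)(C)C | starting material
7 | lithium 4-(trimethylsilyl)buta-1,3-diyn-1-ide | [Li+].[C-]#CC#C[Si](C)(C)C | intermediate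
8 | bromo[4-(trimethylsilyl)buta-1,3-diyn-1-yl]zinc | Br[Zn]C#CC#C[Si](C)(C)C | intermediate
9 | trimethyl[(5E,7E,9S)-7,9-dimethylundeca-5,7-dien-1,3-diyn-1-yl]silane | CC[C@H](C)/C=C(C)/C=C/C#CC#C[Si](C)(C)C | intermediate
10 | ethyl (S)-lactate | C[C@H](O)C(=O)OCC | starting material
11 | ethyl (S)-2-[(tert-butyldimethylsilyl)oxy]propanoate | C[C@H](O[Si](C)(C)C(C)(C)C)C(=O)OCC | intermediate
12 | (S)-2-[(tert-butyldimethylsilyl)oxy]-N-methoxy-N-methylpropanamide | C[C@H](O[Si](C)(C)C(C)(C)C)C(=O)N(C)OC | intermediate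
13 | lithium (5E,7E,9S)-7,9-dimethylundeca-5,7-dien-1,3-diyn-1-ide | [Li+].CC[C@H](C)/C=C(C)/C=C/C#CC#[C-] | intermediate
14 | (2S,8E,10E,12S)-2-[(tert-butyldimethylsilyl)oxy]-10,12-dimethyltetradeca-8,10-dien-4,6-diyn-3-one | CC[C@H](C)/C=C(C)/C=C/C#CC#CC(=O)[C@H](C)O[Si](C)(C)C(C)(C)C | intermediate
15 | ethyl 5-methylisoxazole-4-carboxylate | CCOC(=O)c1cnoc1C | starting material
16 | (5-methylisoxazol-4-yl)methanol | Cc1oncc1CO | intermediate
17 | 4-{[(tert-butyldimethylsilyl)oxy]methyl}-5-methylisoxazole | Cc1oncc1CO[Si](C)(C)C(C)(C)C | intermediate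
18 | (Z)-4-amino-3-{[(tert-butyldimethylsilyl)oxy]methyl}but-3-en-2-one | CC(=O)/C(CO[Si](C)(C)C(C)(C)C)=C\N | intermediate
19 | (Z)-3-{[(tert-butyldimethylsilyl)oxy]methyl}-4-hydroxybut-3-en-2-one (enol of 2-{[(tert-butyldimethylsilyl)oxy]methyl}-3-oxobutanal) | CC(=O)/C(CO[Si](C)(C)C(C)(C)C)=C\O | intermediate
20 | (2S,3Z,6S)-2-acetyl-6-[(tert-butyldimethylsilyl)oxy]-2-{[(tert-butyldimethylsilyl)oxy]methyl}-3-[(3E,5E,7S)-5,7-dimethylnona-3,5-dien-1-yn-1-yl]-5-oxohept-3-enal (Michael adduct) | CC[C@H](C)/C=C(C)/C=C/C#C/C(=C/C(=O)[C@H](C)O[Si](C)(C)C(C)(C)C)[C@](C=O)(C(C)=O)CO[Si](C)(C)C(C)(C)C | intermediate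
21 | (4S,5R,6R)-4-acetyl-6-[(tert-butyldimethylsilyl)oxy]-4-{[(tert-butyldimethylsilyl)oxy]methyl}-3-[(3E,5E,7S)-5,7-dimethylnona-3,5-dien-1-yn-1-yl]-5-hydroxy-6-methylcyclohex-2-en-1-one | CC[C@H](C)/C=C(C)/C=C/C#CC1=CC(=O)[C@](C)(O[Si](C)(C)C(C)(C)C)[C@H](O)[C@@]1(C(C)=O)CO[Si](C)(C)C(C)(C)C | intermediate
22 | (4S,5R,6R)-4-acetyl-3-[(3E,5E,7S)-5,7-dimethylnona-3,5-dien-1-yn-1-yl]-5,6-dihydroxy-4-(hydroxymethyl)-6-methylcyclohex-2-en-1-one | CC[C@H](C)/C=C(C)/C=C/C#CC1=CC(=O)[C@](C)(O)[C@H](O)[C@@]1(C(C)=O)CO | intermediate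
23 | (7R,8R,8aS)-8a-acetyl-3-[(1E,3E,5S)-3,5-dimethylhepta-1,3-dien-1-yl]-7,8-dihydroxy-7-methyl-1,7,8,8a-tetrahydro-6H-isochromen-6-one | CC[C@H](C)/C=C(C)/C=C/C1=CC2=CC(=O)[C@](C)(O)[C@H](O)[C@@]2(C(C)=O)CO1 | intermediate
24 | (7R,8R,8aS)-8a-acetyl-5-chloro-3-[(1E,3E,5S)-3,5-dimethylhepta-1,3-dien-1-yl]-7,8-dihydroxy-7-methyl-1,7,8,8a-tetrahydro-6H-isochromen-6-one | CC[C@H](C)/C=C(C)/C=C/C1=CC2=C(Cl)C(=O)[C@](C)(O)[C@H](O)[C@@]2(C(C)=O)CO1 | target

**Step count and risks**

Total step count: 13. Longest linear sequence: 8 steps (steps 1, 2, 3, 6, 10, 11, 12, 13).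

Steps most likely to fail:

1. Step 10 (Proposed new method). What may go wrong: insufficient facial discrimination at C8a in the catalytic conjugate addition, which would give a mixture that differs from the wanted series only relative to the remote side-chain stereocentre. Fallback with known chemistry: setting out from 18 (isolated after the hydrogenation stage of step 9) and 14, transamination of 18 with L-valine diethylamide (EtOH, 60 °C) would give the chiral enaminone F1. With Cu(OAc)2·H2O (5 mol%) in acetone at rt, F1 would add to 14 through its copper azaenolate while the auxiliary screens one face of C8a (auxiliary-controlled Michael reaction of enamines of 2-substituted 1,3-dicarbonyl compounds, an established way to quaternary stereocentres), giving the aldimine F2. Mild aqueous citric acid would release the auxiliary and the aldehyde, giving Michael adduct 20, where the fallback rejoins the route; 20 is then closed to 21 with LiCl/DBU as in the second stage of step 10. The enantiomeric auxiliary is available if the other face is needed.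

2. Step 13. What may go wrong: poor site selectivity of the electrophilic chlorination (attack at C4 instead of C5, or double chlorination). Fallback: setting out from 22, iodocyclisation with N-iodosuccinimide (NaHCO3, CH2Cl2, 0 °C, dark; 6-endo-dig attack of the C1 hydroxyl on the iodonium-activated alkyne) would give the 4-iodo pyran F3, in which C4 is blocked. NCS could then chlorinate only C5, giving the 5-chloro-4-iodo compound F4. Pd(PPh3)4 (5 mol%) with Bu3SnH in THF would remove the iodine selectively, because the C–I bond undergoes oxidative addition far more readily than C–Cl, and would give 24, where the fallback rejoins the route.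

3. Step 6. What may go wrong: oligomerisation of the polyunsaturated lithium acetylide 13 or attack of methyllithium on the conjugated diyne before acylation. Fallback without organolithium reagents: setting out from 9 and 11, K2CO3 in MeOH would remove the silyl group of 9 to give the terminal diyne F5, and iBu2AlH (CH2Cl2, −78 °C) would reduce 11 to (S)-2-[(tert-butyldimethylsilyl)oxy]propanal F6. Zinc triflate/triethylamine-mediated addition of F5 to F6 would give the propargylic alcohol F7 (mixture of carbinol epimers, of no consequence), and Dess–Martin periodinane would oxidise it to 14, where the fallback rejoins the route.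

**Further compounds**

F1 | step 10 | (S)-2-{[(Z)-2-acetyl-3-[(tert-butyldimethylsilyl)oxy]prop-1-en-1-yl]amino}-N,N-diethyl-3-methylbutanamide (enaminone of 19 with L-valine diethylamide) | CC(=O)/C(CO[Si](C)(C)C(C)(C)C)=C\N[C@@H](C(C)C)C(=O)N(CC)CC
F2 | step 10 | aldimine of Michael adduct 20 with L-valine diethylamide | CC[C@H](C)/C=C(C)/C=C/C#C/C(=C/C(=O)[C@H](C)O[Si](C)(C)C(C)(C)C)[C@](/C=N/[C@@H](C(C)C)C(=O)N(CC)CC)(C(C)=O)CO[Si](C)(C)C(C)(C)C
F3 | step 13 | (7R,8R,8aS)-8a-acetyl-3-[(1E,3E,5S)-3,5-dimethylhepta-1,3-dien-1-yl]-7,8-dihydroxy-4-iodo-7-methyl-1,7,8,8a-tetrahydro-6H-isochromen-6-one | CC[C@H](C)/C=C(C)/C=C/C1=C(I)C2=CC(=O)[C@](C)(O)[C@H](O)[C@@]2(C(C)=O)CO1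
F4 | step 13 | (7R,8R,8aS)-8a-acetyl-5-chloro-3-[(1E,3E,5S)-3,5-dimethylhepta-1,3-dien-1-yl]-7,8-dihydroxy-4-iodo-7-methyl-1,7,8,8a-tetrahydro-6H-isochromen-6-one | CC[C@H](C)/C=C(C)/C=C/C1=C(I)C2=C(Cl)C(=O)[C@](C)(O)[C@H](O)[C@@]2(C(C)=O)CO1
F5 | step 6 | (5E,7E,9S)-7,9-dimethylundeca-5,7-dien-1,3-diyne | CC[C@H](C)/C=C(C)/C=C/C#CC#C
F6 | step 6 | (S)-2-[(tert-butyldimethylsilyl)oxy]propanal | C[C@H](O[Si](C)(C)C(C)(C)C)C=O
F7 | step 6 | (2S,8E,10E,12S)-2-[(tert-butyldimethylsilyl)oxy]-10,12-dimethyltetradeca-8,10-dien-4,6-diyn-3-ol (both C3 epimers) | CC[C@H](C)/C=C(C)/C=C/C#CC#CC(O)[C@H](C)O[Si](C)(C)C(C)(C)C
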